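**Retrosynthetic overview**

1. Starting materials are 1-hexacosanol (1), cyclopropanone ethyl hemiketal, i.e. 1-ethoxycyclopropan-1-ol (2), and 4-bromophenol (3).
2. C–O disconnection: hemiketal exchange of 1 with 2 gives 1-(hexacosyloxy)cyclopropan-1-ol (4), a masked ester homoenolate.
3. Key C–C disconnection of the target, hexacosyl 3-(4-hydroxyphenyl)propanoate (5), is the aryl–Cβ bond. Pd-mediated ring opening of 4 gives a β-palladated ester (d3 homoenolate) that couples with the aryl electrophile 3; the same ring opening creates the ester C=O.
4. Ring order: no ring is built. The arene is bought and the cyclopropane is opened in the key step.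

Assumption: the target is achiral (no stereocentres) and the chain is unbranched C26, so no stereocontrol is needed.

**Step 1**

Reactants: 1 1-hexacosanol; 2 1-ethoxycyclopropan-1-ol; 3 4-bromophenol

Product: 5 hexacosyl 3-(4-hydroxyphenyl)propanoate, via 1-(hexacosyloxy)cyclopropan-1-ol 4 (not isolated)

Conditions: (i) 2 (3 equiv), PhMe, 70 °C, N2 sweep (−EtOH), then volatiles off in vacuo; (ii) same flask, 3 (1.3 equiv), Pd(OAc)2 (5 mol%), XPhos (10 mol%), Cs2CO3 (2.5 equiv), PhMe, 80 °C; pH 7 buffer work-up

Reagents that add atoms: none

Why: Proposed new method: hemiketal exchange (via a trace of free cyclopropanone, as in the known ethyl-to-methyl exchange of 2 in methanol) is pulled to 4 by removing EtOH, and 4 then undergoes Pd-catalysed ring-opening cross-coupling — oxidative addition of 3, Pd-alkoxide formation, strain-driven β-carbon elimination to the ester-chelated palladium homoenolate ArPd–CH2CH2CO2C26H53, and C(sp2)–C(sp3) reductive elimination that the bulky biarylphosphine should favour over β-hydride loss — so the normally electrophilic ester β-carbon is joined as a nucleophile to the electrophilic aryl carbon; the closest known reactions are the Pd-catalysed arylation of cyclopropanols to β-aryl ketones and of 1-alkoxy-1-siloxycyclopropanes to β-aryl esters; no stereocentre is formed.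

**Compound list**

1 | 1-hexacosanol | CCCCCCCCCCCCCCCCCCCCCCCCCCO | starting material
2 | 1-ethoxycyclopropan-1-ol (cyclopropanone ethyl hemiketal) | CCOC1(O)CC1 | starting material
3 | 4-bromophenol | Oc1ccc(Br)cc1 | starting material
4 | 1-(hexacosyloxy)cyclopropan-1-ol | CCCCCCCCCCCCCCCCCCCCCCCCCCOC1(O)CC1 | intermediate
5 | hexacosyl 3-(4-hydroxyphenyl)propanoate | CCCCCCCCCCCCCCCCCCCCCCCCCCOC(=O)CCc1ccc(O)cc1 | target

**Totals**

Total step count: 1 (one flask, two stages). Longest linear sequence: 1.

**Steps most likely to fail**

The route has a single step, so step 1 is the only entry. Its weak points are: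
- Stage (i) may stop short of full exchange, or give oligomeric cyclopropanone ketals once EtOH is stripped.
- Base may open the hemiketal by protonation to hexacosyl propanoate before palladium intercepts it.
- The palladium homoenolate may lose β-hydride, giving the acrylate and then hexacosyl 4-hydroxycinnamate by Heck reaction.
- The caesium phenoxide of 3 may slow oxidative addition.

Fallback for step 1, setting out from 1 and returning at 5: esterify 1 with 3-bromopropanoic acid (cat. TsOH, PhMe, Dean–Stark) to give hexacosyl 3-bromopropanoate F1. Insert zinc (Zn dust activated with 1,2-dibromoethane/TMSCl, LiCl, THF, 50 °C) to give the stoichiometric zinc homoenolate [3-(hexacosyloxy)-3-oxopropyl]zinc bromide F2. Add F2 slowly to 3 with Pd(OAc)2/SPhos in THF at 25–40 °C; this Negishi coupling tolerates the free phenol when the zinc reagent is added slowly, and it delivers 5. The same aryl–Cβ bond is made with the same polarity, but from a preformed ester and a preformed organometallic, with no strained-ring precursor and no base.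

**Further compounds**

F1 | step 1 | hexacosyl 3-bromopropanoate | CCCCCCCCCCCCCCCCCCCCCCCCCCOC(=O)CCBr
F2 | step 1 | [3-(hexacosyloxy)-3-oxopropyl]zinc bromide | CCCCCCCCCCCCCCCCCCCCCCCCCCOC(=O)CC[Zn]Br
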